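(Readings and results stem from a simulated flask from invented constants, noise included.)

Friday's run stalls.

| flask | starting material | partner | time |
|---|---|---|---|
| Monday's | 300 mM | 750 mM |  |
| Wednesday's | 180 mM | 630 mM |  |
| Friday's | 300 mM | 1100 mM |  |
| Sunday's | 300 mM | 2200 mM | 120 min |

| run | time / min | [product] / mM |
|---|---|---|
| Monday's run | 6.8 | 64.1 |
| Monday's run | 21 | 88.5 |
| Monday's run | 40 | 99.2 |
| Monday's run | 63 | 100.6 |
| Monday's run | 90 | 103.7 |
| Monday's run | 120 | 105.1 |
| Wednesday's run | 6.8 | 32.0 |
| Wednesday's run | 21 | 49.1 |
| Wednesday's run | 40 | 53.4 |
| Wednesday's run | 63 | 56.3 |
| Wednesday's run | 90 | 55.8 |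
| Wednesday's run | 120 | 57.7 |
| Friday's run | 6.8 | 90.3 |
| Friday's run | 21 | 121.4 |
| Friday's run | 40 | 130.3 |
| Friday's run | 63 | 134.2 |
| Friday's run | 90 | 138.3 |
| Friday's run | 120 | 135.7 |

(scatter of a reading: 0.9 mM)

- Overall: starting material + partner -> product.
- Constant volume, constant temperature.
- Bound and free are read together.
- An order is taken over about fifteen percent of the charge, up and down.

* reaction order in [starting material] at the outset, round the charge of the Monday's run, defined at two percent of the starting material turned into product (one fixed amount of product, the same in the runs compared)
* reaction order in [partner] at the outset, round the charge of the Monday's run, defined at two percent of the starting material turned into product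
* product in the Sunday's run at 120 min, as a share of the starting material charged

Between 63 min and 120 min, Friday's run gains 1.50 mM of product against a scatter of 0.9 mM per reading, and it stands at 45.2 % of its starting material. So Sunday's run keeps the time of 120 min and changes the partner charge, and the decision is whether twice Friday's charge is worth making.

My own reckoning takes the rate of product formation as a rate constant times starting material times partner, with the constant free to fade in time. With S and R the charges and P the product, this integrates in closed form:

B = ln[ S(R − P) / (R(S − P)) ] / (R − S)

The last readings give 0.645 M⁻¹ for Wednesday's run, 0.623 M⁻¹ for Monday's and 0.588 M⁻¹ for Friday's, smaller at each step up in partner. This B is the reaction budget, the time integral of the fading constant up to 120 min. Multiplied by a concentration, it plays the part of elapsed time over time constant in a first-order lag.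

Turned round, with x = exp[B(R − S)], the budget gives the share of starting material converted:

P/S = R(x − 1) / (Rx − S)

Friday's budget on Sunday's charge gives x = 3.06 and a share of 70.4 %, which I read as the high side, since Friday's budget is smaller than Monday's.

The forecast says 65 % (60 % to 71 %), less than my figure, on the grounds that “equilibrium gives about 63% and decay about 69%, so I expect about 65%”. It puts both orders at 0.95. Even its low end is more than Friday's share, so the charge stands.

Sunday's run gives 67.1 % at 120 min. Round Monday's charge, the orders at the outset are 0.93 in starting material and 1.4 in partner, the latter above the forecast's 0.95.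

    2 partner ⇌ reagent dimer, settled at all times (0.5560 M⁻¹)
    starting material + reagent dimer → product + partner (0.7620 M⁻¹ min⁻¹)
    2 partner → lost reagent (0.2538 M⁻¹ min⁻¹)
    starting material + partner ⇌ idle substrate-reagent adduct, settled at all times (0.9110 M⁻¹)

With two percent of Monday's starting material turned, Friday's run makes product at 27 mM min⁻¹ against 16 mM min⁻¹ in Monday's run, 1.7 times as fast. Put through the same integral, Sunday's share corresponds to a budget of 0.534 M⁻¹, below Friday's 0.588 M⁻¹.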